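## Structural features

The target 16 is a 1-aryl-1,2-dihydronaphthalene lignan. A 6,7,8-trimethoxylated benzo ring (ring A, C4a to C8a) is fused to a six-membered carbocycle (ring B: C1, C2, C3, C4, C4a, C8a) that carries a 3,4-dimethoxyphenyl group on C1. C2 and C3 bear hydroxymethyl groups (C9 and C10), and C3=C4 is a trisubstituted alkene conjugated with ring A. The only stereocentres, C1 (R) and C2 (S), are adjacent, with the aryl group and the C9 arm trans; C1 is a diarylmethine that lies peri to the C8 methoxy group. The fragile points are the doubly benzylic C1–H, the dihydronaphthalene (one alkene shift and one dehydrogenation from a naphthalene), the allylic C10 alcohol, and the 1,4-diol, which can close to an ether under acid. The real difficulty is twofold: fixing the absolute configuration of a methine whose two aryl groups differ only in substitution, and closing ring B with C2 trans to C1 without aromatising the ring. The feature used is that C2 and C3 are each α to a carboxyl-level carbon (C9, C10), so C2–C3 is the central bond of a succinate. With a carbonyl at C4, C3 becomes the carbon of a β-keto ester, and the two carbons can be joined as enolates by oxidation.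

## Logic of the disconnections

**16 to 15.** No carbon–carbon bond is cut; the C9 and C10 alcohols are raised to esters. This keeps both carbons at the carboxyl level that the earlier steps need and confines the acid-sensitive diol to the last flask, so no protecting group is required. The forward step must reduce the conjugated C10 ester in 1,2-fashion and the C9 ester next to C2 without alkene shift or epimerisation.

**15 to 13 to 12.** The C3=C4 alkene is exchanged for oxygen at C4: formal hydration gives 13, and oxidation of C4 gives the ketone 12 (forward: hydride reduction, then elimination through 14). The C4 carbonyl is what makes C3 an easily formed and oxidisable enolate carbon, so the alkene is best derived from it. Elimination can only run toward C3, because C4a is aromatic, but the base must be mild enough to leave C2–H alone.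

**12 to 10 (through 11).** The C2–C3 bond is cut, opening ring B to an acyclic chain in which C2 is α to an ester and C3 is the methylene of a β-keto ester. Both carbons are natural nucleophiles, so the bond is made by removing two electrons from the bis-enolate 11. The gain is one ring and two stereocentres, leaving a single stereocentre (C1). The forward step must pair the two different enolates within one molecule, avoid oligomers, and place C2 trans to C1. The two ester alkyl groups are spectators and stay unlike, because each arrives with its own building block and both are reduced away at the end. If C2 needs correcting, this is better done at 15 (C2–H allylic and α to an ester) than at 12, where C3 is deprotonated first.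

**10 to 8 and 9.** The C3–C4 bond is cut. The β-keto ester is returned to an aryl aldehyde and a two-carbon diazo ester, which supplies C3 and C10 in one step without base. The forward step needs hydride migration, not aryl migration, after addition to the aldehyde.

**8 to 7.** The C4–C4a bond is cut and the formyl carbon is returned to a one-carbon carbonyl source. The bromine of 7 marks C4a from the start and is inert in the earlier steps. The forward carbonylation must tolerate the ester and an ortho-substituted, electron-rich bromide.

**7 to 5 and 6.** The bond between C1 and the dimethoxyphenyl ring is cut. This is the only point at which absolute configuration is introduced, and it reduces the problem to an achiral cinnamate and an arylboron reagent. The forward step must discriminate the faces of a β-aryl enoate that is substituted at both ortho positions.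

**5 to 3 and 4, and 3 to 1 (through 2).** The C1=C2 alkene is cut to an aldehyde and a stabilised ylide, and the C1–C8a bond is cut by removing the formyl group. In 1 the only free ring positions are two equivalent carbons between bromine and methoxy, so formylation gives the needed substitution pattern without a regiochemical question.

## Other disconnections considered

**Alternative 1:** gold-catalysed formal [4+2] cyclisation of an aryl enyne.
- **Cut:** C2–C3 and C8a–C1, with C9 and C10 joined through an ether oxygen as tether.
- **Forward key step:** the aryl alkynyl cinnamyl ether A1 would be treated with DTBM-SEGPHOS(AuCl)2 and AgSbF6 (cationic monovalent gold). The E-alkene would attack the activated alkyne through C2 at C3 (5-exo), the developing C1 cation would be captured by the ortho carbon C8a of ring A, and protodeauration would give A2, the cyclic ether of 16, with C3=C4 already in place.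
- **In favour:** two C–C bonds, two rings and both stereocentres would form in one catalytic step. The E-alkene should translate into the trans C1/C2 relation. A1 should be reachable in about three steps (Sonogashira coupling, Williamson etherification). No oxidation-state detour at C4 is needed.
- **Against:** enantio-induction by linear two-coordinate gold depends strongly on the substrate. The electron-rich dimethoxyphenyl group stabilises an open C1 cation, which threatens both stereospecificity and enantiomeric purity. Above all, A2 is not the diol: two alkyl C–O bonds must be cleaved, or C10 oxidised and reduced again, in the presence of five aryl methyl ethers, a doubly benzylic C1–H and a ring that aromatises easily.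
- **Comparison:** the alternative is the better plan in convergence and bonds made per step, and in setting both stereocentres by the catalyst at the moment of bond formation. It is the equal of the chosen plan in making the same C2–C3 bond. The chosen plan is better on structure, because C9 and C10 travel as esters that one hydride step turns into the diol. On step count the alternative should be shorter to the skeleton (about four steps to A2 against six to 12), but the ether opening makes the totals comparable and its last steps far less certain.

**Alternative 2:** asymmetric quinone Diels–Alder with late aromatisation of ring A.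
- **Cut:** C8a–C1 and C4a–C4, with ring A arriving as a quinone.
- **Forward key step:** diene A3 would add endo to the unsubstituted double bond of quinone A4 under a chiral oxazaborolidinium triflimide to give the cis-fused adduct A5.
- **In favour:** catalysed quinone Diels–Alder reactions of this kind are known for reliable endo- and enantio-control. A4 is symmetric across the reacting alkene, so no regiochemical question arises. C1 would be set by the catalyst.
- **Against:** A5 is far from 16. Ring A must be aromatised with loss of the C5 oxygen and methylation of the C8 oxygen. C3 carries oxygen where C10 is needed, so C10 would have to be added later through an enol triflate. C2 is sp2 in A5 and would be set only later by protonation. Two of the three stereocentres made (C4a, C8a) are destroyed again, and A3 itself needs several steps.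
- **Comparison:** on mechanism the alternative is the equal or the better of the chosen plan for control at C1, since a catalysed cycloaddition is a surer source of enantiopurity than rhodium addition to a doubly ortho-substituted cinnamate. On structure it is the poorer match (wrong oxidation pattern in ring A, one carbon missing). On step economy it should be clearly worse, estimated at well over twelve steps against nine.

**Alternative 3:** aminocatalytic ring closure onto a para-quinone methide.
- **Cut:** C1–C2.
- **Forward key step:** a phosphoric acid would ionise the para-hydroxybenzhydrol of A6 to the para-quinone methide A7, while the aldehyde condenses with a diarylprolinol silyl ether (dienamine activation). Attack through C2 on C1, rearomatisation and hydrolysis would give the trans aldehyde A8.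
- **In favour:** C1 and C2 would be set together under catalyst control, C3=C4 and the C10 oxygen are already present, and no metal is used. Only reduction of the aldehyde, methylation of the phenol and desilylation would remain.
- **Against:** A6 combines an ortho-placed benzhydrol with a β,γ-unsaturated aldehyde of defined alkene geometry on a crowded ring A, and should take more steps than 10 (estimated seven or eight). α- versus γ-attack of the dienamine must be controlled. A8 is an α-chiral β,γ-unsaturated aldehyde that can epimerise or conjugate to C2=C3, so it would have to be reduced at once. The route also depends on a free para-hydroxyl that must be methylated later.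
- **Comparison:** the alternative is the better plan in setting both stereocentres in the ring-closing step and in reaching the correct oxidation state at C4 directly. Its three-step end game is the equal of the chosen one. It closes ring B by a two-electron ionic step instead of an oxidation, so it needs neither strong base nor stoichiometric oxidant. The chosen plan is better in the supply of the cyclisation substrate (five steps from commercial materials), and the totals are expected to be similar or slightly in favour of the chosen plan.

Key step: step 6

**Remarks and assumptions (chemistry)**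
- The dihydronaphthalene numbering of the target is used for all intermediates (C1 aryl-bearing carbon, C9 on C2, C10 on C3).
- Assumption: aryl transfer in step 3 follows the usual facial model for E-enoates under Rh/BINAP ((S)-BINAP, α-si face, here R). If this hindered substrate reversed the sense, (R)-BINAP would be used with no other change.
- The aryl ring of 10 is named with lowest locants (6-acyl-2,3,4-trimethoxyphenyl). Compounds 7, 8 and 10 to 16 carry R at C1 and 12 to 16 carry S at C2, the same spatial arrangement as in the target.

## Route

**Step 1**
Reactants: 1 5-bromo-1,2,3-trimethoxybenzene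
Product: 3 6-bromo-2,3,4-trimethoxybenzaldehyde, via aryl chloromethyl methyl ether 2 (not isolated)
Conditions: Cl2CHOMe, TiCl4, CH2Cl2, −10 to 0 °C; then ice/aq. HCl
Reagents that add atoms: dichloromethyl methyl ether, COC(Cl)Cl; water, O
Why: Rieche formylation (electrophilic aromatic substitution by the TiCl4-activated chloro ether); the only free positions of 1 are two equivalent carbons between Br and OMe, so one aldehyde should result once 2 is hydrolysed on work-up.

**Step 2**
Reactants: 3 6-bromo-2,3,4-trimethoxybenzaldehyde; 4 methyl (triphenylphosphoranylidene)acetate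
Product: 5 methyl (2E)-3-(6-bromo-2,3,4-trimethoxyphenyl)prop-2-enoate
Conditions: toluene, 100 °C
Reagents that add atoms: none
Why: Wittig olefination with a stabilised ylide, which should give the E-enoate; heating compensates for the doubly ortho-substituted aldehyde.

**Step 3**
Reactants: 5 methyl (2E)-3-(6-bromo-2,3,4-trimethoxyphenyl)prop-2-enoate; 6 (3,4-dimethoxyphenyl)boronic acid
Product: 7 methyl (3R)-3-(6-bromo-2,3,4-trimethoxyphenyl)-3-(3,4-dimethoxyphenyl)propanoate
Conditions: Rh(acac)(C2H4)2 (3 mol%), (S)-BINAP, 6 (3 equiv), dioxane/H2O 10:1, 100 °C
Reagents that add atoms: none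
Why: Rhodium-catalysed asymmetric 1,4-addition of an arylboronic acid (Hayashi–Miyaura reaction): the aryl–Rh species adds across the enoate and the oxa-π-allyl rhodium intermediate is protonated by water. C1 is set by the ligand; with (S)-BINAP the aryl group should enter on the α-si face of the E-enoate, which corresponds to R. The aryl bromide is not expected to react with monovalent rhodium under these conditions.

**Step 4**
Reactants: 7 methyl (3R)-3-(6-bromo-2,3,4-trimethoxyphenyl)-3-(3,4-dimethoxyphenyl)propanoate
Product: 8 methyl (3R)-3-(3,4-dimethoxyphenyl)-3-(6-formyl-2,3,4-trimethoxyphenyl)propanoate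
Conditions: Pd(OAc)2 (2 mol%), di(1-adamantyl)-n-butylphosphine, TMEDA, CO/H2 1:1 (5 bar), toluene, 100 °C
Reagents that add atoms: carbon monoxide, [C-]#[O+]
Why: Palladium-catalysed reductive carbonylation (formylation) of an aryl bromide: oxidative addition to zerovalent palladium, CO insertion and hydrogenolysis of the acyl–Pd bond. The bulky electron-rich phosphine suits an electron-rich, ortho-substituted bromide, and the ester and the C1 centre are inert.

**Step 5**
Reactants: 8 methyl (3R)-3-(3,4-dimethoxyphenyl)-3-(6-formyl-2,3,4-trimethoxyphenyl)propanoate; 9 ethyl diazoacetate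
Product: 10 methyl (3R)-3-(3,4-dimethoxyphenyl)-3-[6-(3-ethoxy-3-oxopropanoyl)-2,3,4-trimethoxyphenyl]propanoate
Conditions: SnCl2 (10 mol%), 9 (1.5 equiv), CH2Cl2, rt
Reagents that add atoms: none
Why: Roskamp homologation: the SnCl2-activated aldehyde is attacked by the diazo carbon, and a 1,2-hydride shift with loss of N2 gives the β-keto ester. No base is present, so C1 and the methyl ester are untouched.

**Step 6**
Reactants: 10 methyl (3R)-3-(3,4-dimethoxyphenyl)-3-[6-(3-ethoxy-3-oxopropanoyl)-2,3,4-trimethoxyphenyl]propanoate
Product: 12 3-ethyl 2-methyl (1R,2S,3R)-1-(3,4-dimethoxyphenyl)-6,7,8-trimethoxy-4-oxo-1,2,3,4-tetrahydronaphthalene-2,3-dicarboxylate, via dilithium bis-enolate 11 (not isolated)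
Conditions: LiN(SiMe3)2 (2.3 equiv), THF (0.02 M), −78 °C; then Fe(acac)3 (2.2 equiv), −78 °C to rt; aq. NH4Cl
Reagents that add atoms: none
Why: This is an intramolecular oxidative heterocoupling of two enolates. The first equivalent of LiN(SiMe3)2 gives the stabilised β-keto ester enolate at C3 (the aryl ketone has no other α-hydrogen) and the second gives the ester enolate at C2, so 11 carries both nucleophilic carbons. Fe(acac)3 (trivalent iron) should take one electron from the more electron-rich ester enolate; the α-ester radical at C2 adds to C3 of the neighbouring enolate, and a second equivalent oxidises the resulting ketyl radical anion to complete the C2–C3 bond. The closest known reaction type is the iron- or copper-mediated oxidative coupling of lithium enolates, including intramolecular cases with 1,3-dicarbonyl partners. Ring B closes as a six-membered ring by joining the two ends of the C2–C1–C8a–C4a–C4–C3 chain, formally 6-endo-trig with respect to the C3=C4 enolate bond (6-exo-trig if the acceptor is written in its C3=C10 form). At C2, allylic strain should keep C1–H in the plane of ring A beside the C8 methoxy group and in the plane of the C2 enolate; the C1 aryl group then stands pseudo-axial, and C3, held on the ring A side, should reach C2 so that the C2 ester ends anti to the aryl group (trans). C3 stays acidic, should settle trans to C2 under thermodynamic control, and is flattened later in any case. The step needs hetero- over homocoupling and ring closure over oligomerisation: the tether pairs the two unlike enolates, their different oxidation potentials decide which one is oxidised, and high dilution disfavours intermolecular coupling.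

**Step 7**
Reactants: 12 3-ethyl 2-methyl (1R,2S,3R)-1-(3,4-dimethoxyphenyl)-6,7,8-trimethoxy-4-oxo-1,2,3,4-tetrahydronaphthalene-2,3-dicarboxylate
Product: 13 3-ethyl 2-methyl (1R,2S,3R)-1-(3,4-dimethoxyphenyl)-4-hydroxy-6,7,8-trimethoxy-1,2,3,4-tetrahydronaphthalene-2,3-dicarboxylate (C4 epimers)
Conditions: NaBH4 (1.1 equiv), MeOH/THF, −20 to 0 °C
Reagents that add atoms: none
Why: Hydride reduction of the aryl ketone of a β-keto ester; NaBH4 at low temperature should leave both esters. The C4 configuration is immaterial because C4 becomes sp2 in step 8, and any alkoxy exchange between the esters would be harmless because both are reduced in step 9.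

**Step 8**
Reactants: 13 3-ethyl 2-methyl (1R,2S,3R)-1-(3,4-dimethoxyphenyl)-4-hydroxy-6,7,8-trimethoxy-1,2,3,4-tetrahydronaphthalene-2,3-dicarboxylate
Product: 15 3-ethyl 2-methyl (1R,2S)-1-(3,4-dimethoxyphenyl)-6,7,8-trimethoxy-1,2-dihydronaphthalene-2,3-dicarboxylate, via C4 mesylate 14 (not isolated)
Conditions: MsCl, Et3N, CH2Cl2, 0 °C; then DBU, 0 °C to rt
Reagents that add atoms: none
Why: Mesylation of the benzylic alcohol followed by E1cB elimination: C3–H is the only β-hydrogen and is acidified by the C10 ester, so the alkene can form only as C3=C4, conjugated with ring A and the ester. Short contact with DBU at low temperature should spare C2, whose trans arrangement is also the thermodynamically preferred one.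

**Step 9**
Reactants: 15 3-ethyl 2-methyl (1R,2S)-1-(3,4-dimethoxyphenyl)-6,7,8-trimethoxy-1,2-dihydronaphthalene-2,3-dicarboxylate
Product: 16 [(1R,2S)-1-(3,4-dimethoxyphenyl)-6,7,8-trimethoxy-1,2-dihydronaphthalene-2,3-diyl]dimethanol
Conditions: iBu2AlH (6 equiv), CH2Cl2, −78 to 0 °C; aq. potassium sodium tartrate
Reagents that add atoms: none
Why: iBu2AlH reduction of both esters to primary alcohols, with 1,2-reduction of the enoate to the allylic alcohol. Low temperature and a non-acidic tartrate work-up should protect the alkene, the allylic alcohol and both stereocentres.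

## Compound list

1 | 5-bromo-1,2,3-trimethoxybenzene | COc1cc(Br)cc(OC)c1OC | starting material
2 | 1-bromo-2-[chloro(methoxy)methyl]-3,4,5-trimethoxybenzene (racemic at the new carbon, not isolated) | COC(Cl)c1c(Br)cc(OC)c(OC)c1OC | intermediate
3 | 6-bromo-2,3,4-trimethoxybenzaldehyde | O=Cc1c(Br)cc(OC)c(OC)c1OC | intermediate
4 | methyl (triphenylphosphoranylidene)acetate | COC(=O)C=P(c1ccccc1)(c1ccccc1)c1ccccc1 | starting material
5 | methyl (2E)-3-(6-bromo-2,3,4-trimethoxyphenyl)prop-2-enoate | COC(=O)/C=C/c1c(Br)cc(OC)c(OC)c1OC | intermediate
6 | (3,4-dimethoxyphenyl)boronic acid | COc1ccc(B(O)O)cc1OC | starting material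
7 | methyl (3R)-3-(6-bromo-2,3,4-trimethoxyphenyl)-3-(3,4-dimethoxyphenyl)propanoate | COC(=O)C[C@H](c1ccc(OC)c(OC)c1)c1c(Br)cc(OC)c(OC)c1OC | intermediate
8 | methyl (3R)-3-(3,4-dimethoxyphenyl)-3-(6-formyl-2,3,4-trimethoxyphenyl)propanoate | COC(=O)C[C@H](c1ccc(OC)c(OC)c1)c1c(C=O)cc(OC)c(OC)c1OC | intermediate
9 | ethyl diazoacetate | CCOC(=O)C=[N+]=[N-] | starting material
10 | methyl (3R)-3-(3,4-dimethoxyphenyl)-3-[6-(3-ethoxy-3-oxopropanoyl)-2,3,4-trimethoxyphenyl]propanoate | COC(=O)C[C@H](c1ccc(OC)c(OC)c1)c1c(C(=O)CC(=O)OCC)cc(OC)c(OC)c1OC | intermediate
11 | dilithium bis-enolate of 10 (ester enolate at C2, β-keto ester enolate at C3; R at C1; not isolated) | COC(O[Li])=C[C@H](c1ccc(OC)c(OC)c1)c1c(C(O[Li])=CC(=O)OCC)cc(OC)c(OC)c1OC | intermediate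
12 | 3-ethyl 2-methyl (1R,2S,3R)-1-(3,4-dimethoxyphenyl)-6,7,8-trimethoxy-4-oxo-1,2,3,4-tetrahydronaphthalene-2,3-dicarboxylate | COc1ccc([C@@H]2c3c(cc(OC)c(OC)c3OC)C(=O)[C@H](C(=O)OCC)[C@H]2C(=O)OC)cc1OC | intermediate
13 | 3-ethyl 2-methyl (1R,2S,3R)-1-(3,4-dimethoxyphenyl)-4-hydroxy-6,7,8-trimethoxy-1,2,3,4-tetrahydronaphthalene-2,3-dicarboxylate (C4 epimers) | COc1ccc([C@@H]2c3c(cc(OC)c(OC)c3OC)C(O)[C@H](C(=O)OCC)[C@H]2C(=O)OC)cc1OC | intermediate
14 | 3-ethyl 2-methyl (1R,2S,3R)-1-(3,4-dimethoxyphenyl)-6,7,8-trimethoxy-4-[(methylsulfonyl)oxy]-1,2,3,4-tetrahydronaphthalene-2,3-dicarboxylate (C4 epimers, not isolated) | COc1ccc([C@@H]2c3c(cc(OC)c(OC)c3OC)C(OS(C)(=O)=O)[C@H](C(=O)OCC)[C@H]2C(=O)OC)cc1OC | intermediate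
15 | 3-ethyl 2-methyl (1R,2S)-1-(3,4-dimethoxyphenyl)-6,7,8-trimethoxy-1,2-dihydronaphthalene-2,3-dicarboxylate | COc1ccc([C@@H]2c3c(cc(OC)c(OC)c3OC)C=C(C(=O)OCC)[C@H]2C(=O)OC)cc1OC | intermediate
16 | [(1R,2S)-1-(3,4-dimethoxyphenyl)-6,7,8-trimethoxy-1,2-dihydronaphthalene-2,3-diyl]dimethanol | COc1ccc([C@@H]2c3c(cc(OC)c(OC)c3OC)C=C(CO)[C@H]2CO)cc1OC | target

## Step count and least certain steps

Total: 9 steps. Longest linear sequence: 9 steps (1 to 16); 4, 6 and 9 enter as commercial building blocks.

**Step 6 (key step).** The second deprotonation, next to an already anionic β-keto ester, may be incomplete, and single-electron oxidation may then lead to intermolecular coupling through C3, to oxygenation by adventitious air, or to closure with the C2 ester cis to the aryl group. The fallback makes C2–C3 by alkylation and closes ring B at C3–C4. It sets out from 7.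
- Alkylation of the lithium ester enolate of 7 (LiN(iPr)2, THF, −78 °C) with ethyl bromoacetate would give the bromo succinate 4-ethyl 1-methyl 2-[(R)-(6-bromo-2,3,4-trimethoxyphenyl)(3,4-dimethoxyphenyl)methyl]butanedioate F1.
- Palladium-catalysed methoxycarbonylation of the bromide (Pd(OAc)2, dppf, CO 1 atm, MeOH, Et3N, DMF, 80 °C) would give the triester 4-ethyl 1-methyl 2-{(R)-(3,4-dimethoxyphenyl)[2,3,4-trimethoxy-6-(methoxycarbonyl)phenyl]methyl}butanedioate F2.
- A Dieckmann condensation (LiN(SiMe3)2 or KOtBu, THF, −78 °C to rt) would return to 12. Only attack through C3 gives a β-keto ester that keeps an acidic hydrogen, so the reversible Claisen manifold should funnel to the six-membered ring.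
- The price is that C2 forms in an open chain; its epimers would have to be separated or converged by base equilibration at the stage of 15.

**Step 3.** Addition to a β-aryl enoate substituted at both ortho positions may be slow, so that protodeboronation of 6 outruns aryl transfer, and the face selectivity may be lower than for simple cinnamates. The fallback replaces catalyst control by an auxiliary. It sets out from 5.
- Saponification (LiOH, THF/H2O) would give (2E)-3-(6-bromo-2,3,4-trimethoxyphenyl)prop-2-enoic acid F3.
- Activation with pivaloyl chloride/Et3N and acylation of lithiated (S)-4-phenyl-1,3-oxazolidin-2-one would give the enoyl imide (4S)-3-[(2E)-3-(6-bromo-2,3,4-trimethoxyphenyl)prop-2-enoyl]-4-phenyl-1,3-oxazolidin-2-one F4.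
- Copper-mediated conjugate addition of 3,4-dimethoxyphenylmagnesium bromide (CuBr·SMe2, THF, −40 °C) should occur anti to the phenyl group of the magnesium-chelated s-cis imide and give the R adduct (4S)-3-[(3R)-3-(6-bromo-2,3,4-trimethoxyphenyl)-3-(3,4-dimethoxyphenyl)propanoyl]-4-phenyl-1,3-oxazolidin-2-one F5.
- Methanolysis (NaOMe, MeOH, 0 °C) would return to 7 and release the auxiliary.

**Step 4.** Hydrodebromination may compete with CO insertion at the hindered, electron-rich bromide, and conversion may stall. The fallback installs the carbon by cross-coupling and reveals the aldehyde by oxidative cleavage. It sets out from 7.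
- Suzuki–Miyaura coupling with potassium vinyltrifluoroborate (PdCl2(dppf), Cs2CO3, THF/H2O, 80 °C) would give the styrene methyl (3R)-3-(3,4-dimethoxyphenyl)-3-(6-ethenyl-2,3,4-trimethoxyphenyl)propanoate F6.
- Lemieux–Johnson cleavage (OsO4 cat., NaIO4, 2,6-lutidine, dioxane/H2O) would return to 8.

**Step 5.** With an electron-rich aryl aldehyde, aryl migration may compete with hydride migration after addition of the diazo ester, and the hindered aldehyde may react slowly. The fallback uses addition and oxidation. It sets out from 8.
- Reformatsky addition (Zn, ethyl bromoacetate, THF, 50 °C; neutral, so the methyl ester is spared) would give the hydroxy ester methyl (3R)-3-(3,4-dimethoxyphenyl)-3-[6-(3-ethoxy-1-hydroxy-3-oxopropyl)-2,3,4-trimethoxyphenyl]propanoate F7.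
- Oxidation with Dess–Martin periodinane (CH2Cl2, rt) would return to 10.

**Step 8.** Deprotonation at C2 of the product by the amine base may shift the alkene to C2=C3, which opens the way to epimerisation and to air oxidation to the naphthalene. The fallback removes the C4 oxygen without an elimination step. It sets out from 12.
- O-Triflation of the β-keto ester enolate (NaH, PhNTf2, THF, 0 °C) would give the enol triflate 3-ethyl 2-methyl (1R,2S)-1-(3,4-dimethoxyphenyl)-6,7,8-trimethoxy-4-[(trifluoromethanesulfonyl)oxy]-1,2-dihydronaphthalene-2,3-dicarboxylate F8.
- Palladium-catalysed formate reduction (Pd(OAc)2, PPh3, HCO2H, Et3N, DMF, 60 °C) would return to 15, by-passing 13 and 14.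

## Further compounds

F1 | step 6 | 4-ethyl 1-methyl 2-[(R)-(6-bromo-2,3,4-trimethoxyphenyl)(3,4-dimethoxyphenyl)methyl]butanedioate (C2 epimers) | CCOC(=O)CC(C(=O)OC)[C@H](c1ccc(OC)c(OC)c1)c1c(Br)cc(OC)c(OC)c1OC
F2 | step 6 | 4-ethyl 1-methyl 2-{(R)-(3,4-dimethoxyphenyl)[2,3,4-trimethoxy-6-(methoxycarbonyl)phenyl]methyl}butanedioate (C2 epimers) | CCOC(=O)CC(C(=O)OC)[C@H](c1ccc(OC)c(OC)c1)c1c(C(=O)OC)cc(OC)c(OC)c1OC
F3 | step 3 | (2E)-3-(6-bromo-2,3,4-trimethoxyphenyl)prop-2-enoic acid | OC(=O)/C=C/c1c(Br)cc(OC)c(OC)c1OC
F4 | step 3 | (4S)-3-[(2E)-3-(6-bromo-2,3,4-trimethoxyphenyl)prop-2-enoyl]-4-phenyl-1,3-oxazolidin-2-one | O=C(/C=C/c1c(Br)cc(OC)c(OC)c1OC)N1C(=O)OC[C@@H]1c1ccccc1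
F5 | step 3 | (4S)-3-[(3R)-3-(6-bromo-2,3,4-trimethoxyphenyl)-3-(3,4-dimethoxyphenyl)propanoyl]-4-phenyl-1,3-oxazolidin-2-one | O=C(C[C@H](c1ccc(OC)c(OC)c1)c1c(Br)cc(OC)c(OC)c1OC)N1C(=O)OC[C@@H]1c1ccccc1
F6 | step 4 | methyl (3R)-3-(3,4-dimethoxyphenyl)-3-(6-ethenyl-2,3,4-trimethoxyphenyl)propanoate | COC(=O)C[C@H](c1ccc(OC)c(OC)c1)c1c(C=C)cc(OC)c(OC)c1OC
F7 | step 5 | methyl (3R)-3-(3,4-dimethoxyphenyl)-3-[6-(3-ethoxy-1-hydroxy-3-oxopropyl)-2,3,4-trimethoxyphenyl]propanoate (carbinol epimers) | COC(=O)C[C@H](c1ccc(OC)c(OC)c1)c1c(C(O)CC(=O)OCC)cc(OC)c(OC)c1OC
F8 | step 8 | 3-ethyl 2-methyl (1R,2S)-1-(3,4-dimethoxyphenyl)-6,7,8-trimethoxy-4-[(trifluoromethanesulfonyl)oxy]-1,2-dihydronaphthalene-2,3-dicarboxylate | COc1ccc([C@@H]2c3c(cc(OC)c(OC)c3OC)C(OS(=O)(=O)C(F)(F)F)=C(C(=O)OCC)[C@H]2C(=O)OC)cc1OC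
A1 | alternative 1 | 4-[(1E)-3-{[3-(3,4,5-trimethoxyphenyl)prop-2-yn-1-yl]oxy}prop-1-en-1-yl]-1,2-dimethoxybenzene | COc1ccc(/C=C/COCC#Cc2cc(OC)c(OC)c(OC)c2)cc1OC
A2 | alternative 1 | (3aS,4R)-4-(3,4-dimethoxyphenyl)-5,6,7-trimethoxy-1,3,3a,4-tetrahydronaphtho[2,3-c]furan | COc1ccc([C@@H]2c3c(cc(OC)c(OC)c3OC)C=C4COC[C@@H]24)cc1OC
A3 | alternative 2 | tert-butyl{[(2E)-3-(3,4-dimethoxyphenyl)-2-(1-{[tri(propan-2-yl)silyl]oxy}ethenyl)prop-2-en-1-yl]oxy}dimethylsilane | COc1ccc(/C=C(\CO[Si](C)(C)C(C)(C)C)C(=C)O[Si](C(C)C)(C(C)C)C(C)C)cc1OC
A4 | alternative 2 | 2,3-dimethoxycyclohexa-2,5-diene-1,4-dione | COC1=C(OC)C(=O)C=CC1=O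
A5 | alternative 2 | cis-fused endo adduct 6-{[tert-butyl(dimethyl)silyl]oxymethyl}-5-(3,4-dimethoxyphenyl)-2,3-dimethoxy-7-{[tri(propan-2-yl)silyl]oxy}-4a,5,8,8a-tetrahydronaphthalene-1,4-dione | COc1ccc([C@@H]2[C@@H]3C(=O)C(OC)=C(OC)C(=O)[C@@H]3CC(O[Si](C(C)C)(C(C)C)C(C)C)=C2CO[Si](C)(C)C(C)(C)C)cc1OC
A6 | alternative 3 | (3E)-3-{[tert-butyl(dimethyl)silyl]oxymethyl}-4-{2-[hydroxy(4-hydroxy-3-methoxyphenyl)methyl]-3,4,5-trimethoxyphenyl}but-3-enal (racemic carbinol) | O=CC/C(CO[Si](C)(C)C(C)(C)C)=C\c1cc(OC)c(OC)c(OC)c1C(O)c1ccc(O)c(OC)c1
A7 | alternative 3 | (3E)-3-{[tert-butyl(dimethyl)silyl]oxymethyl}-4-{3,4,5-trimethoxy-2-[(3-methoxy-4-oxocyclohexa-2,5-dien-1-ylidene)methyl]phenyl}but-3-enal | COC1=CC(=Cc2c(OC)c(OC)c(OC)cc2/C=C(\CC=O)CO[Si](C)(C)C(C)(C)C)C=CC1=O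
A8 | alternative 3 | (1R,2S)-3-{[tert-butyl(dimethyl)silyl]oxymethyl}-1-(4-hydroxy-3-methoxyphenyl)-6,7,8-trimethoxy-1,2-dihydronaphthalene-2-carbaldehyde | Oc1ccc([C@@H]2c3c(cc(OC)c(OC)c3OC)C=C(CO[Si](C)(C)C(C)(C)C)[C@H]2C=O)cc1OC
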